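The rate constants belong to no real substance; no experiment stands behind them.

Slowness is where we start: in these flasks a coupling has to compete with the loss of what it makes. The flasks differ in how the charges go in, and summer also in the temperature of its addition.

| flask | substrate | partner | temperature | time | remark |
|---|---|---|---|---|---|
| midnight | 1.0 mM | 1.50 mM (fed, over 5.0 s) | 25 °C | 25 s | all else is in the flask from the start; the feed brings no volume worth counting |
| dawn | 1.0 mM (fed, over 5.0 s) | 1.50 mM | 25 °C | 25 s | all else is in the flask from the start; the feed brings no volume worth counting |
| summer | 1.0 mM | 1.50 mM (fed, over 5.0 s) |  | 25 s | the addition at 5 °C, then warmed to 25 °C; the feed brings no volume worth counting |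
| winter | 1.0 mM | 1.50 mM | 25 °C | 25 s | everything together at the start |

    substrate ⇌ open intermediate (K1 = 0.99, k1 = 0.12 s⁻¹, Ea1 = 72.0 kJ mol⁻¹, ΔH1 = −8.00 kJ mol⁻¹)
    partner → second intermediate (k2 = 0.032 s⁻¹, Ea2 = 85.0 kJ mol⁻¹)
    open intermediate + second intermediate → target (k3 = 54 L mol⁻¹ s⁻¹, Ea3 = 41.0 kJ mol⁻¹)
    target → over-reaction product (k4 = 0.094 s⁻¹, Ea4 = 70.0 kJ mol⁻¹)
    partner → decomposed reagent (k5 = 0.080 s⁻¹, Ea5 = 72.0 kJ mol⁻¹)
    (constants at 25 °C)

- the list of constants is for 25 °C, to be carried to other temperatures by the activation energies and enthalpies

- the best flask by share of target in target plus over-reaction product; "all alike" if 1.5 percentage points covers them all (midnight / dawn / summer / winter / all alike)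
- share of target in target plus over-reaction product at the end, midnight
- share of target in target plus over-reaction product at the end, dawn
- share of target in target plus over-reaction product at the end, summer
- share of target in target plus over-reaction product at the end, winter

We keep a ledger of the partner, at 25 °C.

First entry: partner decomposes faster than it gives second intermediate. Both steps are first order in partner, so this comparison does not drift as partner falls. Of the partner used, 71.4% becomes decomposed reagent, which is 1.07 mM of the charge once the books close.

Second entry: the rest of the charge, 0.429 mM, goes to second intermediate. That is less than the substrate charged, so partner is the limiting reagent.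

Third entry: we take the opening at equilibrium, with 49.7% of the substrate charged standing open, and on that estimate second intermediate couples at a pseudo-first-order rate of

0.0269 s⁻¹

Fourth entry: target goes on to over-reaction product at 0.094 s⁻¹, faster than that coupling. So the last line of the ledger depends on the age of the target.

Our assumption is that coupling runs steadily once the opening has relaxed, after a lag of 4.15 s. Call the open window the time from that moment to the end of the run: 20.9 s in winter. For midnight and dawn we also take off the mean delay of the feed, 2.50 s, which leaves 18.4 s. In summer we count the cold addition as dead time and the warming as instant, which leaves 15.9 s.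

A steady source feeding a first-order loss keeps a share (one − e^−x)/x, where x is the loss constant times the window:

winter: 43.8%

midnight: 47.6%

dawn: 47.6%

summer: 52.0%

Our best flask is summer.

The forecast named summer, with 49% for midnight, 47% for dawn, 53% for summer and 45.5% for winter, holding that the cold addition “nearly freezes the chemistry”.

The simulation gives summer as best: 53.2% there, against 48.0% for midnight, 47.3% for dawn and 45.1% for winter. In winter at 25.0 s the flask holds target 5.83% and over-reaction product 7.11% of the substrate charged, with [open intermediate] at 41.9% and [second intermediate] at 0.273 mM. Those readings give a coupling rate at that moment of 0.00617 mM s⁻¹. Dividing the amount coupled by that end rate gives 21.0 s, close to the open window of 20.9 s.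

Take the neighbour flask, winter read at 6.0 s. Its open window is 1.85 s, and the kept share comes to 91.8%. The computed share is 85.4%.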